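# Proposed total synthesis of (3R,3aS,4S,8aR)-3-hydroxy-6,8a-dimethyl-3-(propan-2-yl)-1,2,3,3a,4,5,8,8a-octahydroazulen-4-yl 3,4-dimethoxybenzoate

## Analysis of the target

The target is the 3,4-dimethoxybenzoate of a daucane-type diol: a cyclopentane (C1–C5) fused across the C1–C5 bond to a cycloheptene (C1, C5, C6–C10). The numbering used below is: C1 quaternary ring-fusion carbon (CH3), C2 and C3 CH2, C4 tertiary carbinol carbon carrying the isopropyl group, C5 ring-fusion CH, C6 the carbon carrying the ester oxygen, C7 CH2, C8(CH3)=C9 the trisubstituted alkene, C10 CH2. There are four stereocentres, (1R,4R,5S,6S) in this numbering, three contiguous and the fourth quaternary and adjacent. H-5 is anti to the C1 methyl (trans ring fusion), the C4 hydroxyl is syn to the C1 methyl, and the C6 oxygen is syn to H-5, so O-4 and O-6 form a 1,3-anti pair. Sensitive points are the tertiary alcohol (ionisation, dehydration), the alkene C8=C9, which lies β,γ to C6 and would move into conjugation in any C6 ketone under base, and the hindered secondary carbinol that must be acylated next to a tertiary one. The difficulty lies in the seven-membered ring with its alkene in one defined position, in the all-carbon quaternary centre C1 beside the ring-fusion CH, and in the trans 5–7 fusion, which ring closures onto C5 from a chain on C1 do not give kinetically. The feature the plan exploits: the chain C7–C8(CH3)=C9–C10 is an isoprene unit that bridges the oxygenated C6 and the quaternary C1. With C5–C6 drawn as a second alkene, the seven-membered ring is a cyclohepta-1,4-diene (C5=C6, C7, C8=C9), and its σ-bond C1–C10 is the retron of a cis-divinylcyclopropane Cope rearrangement.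

## Retrosynthetic reasoning

**Ester C6–O.** Target 26 is cut at the acyl–oxygen bond to diol 24 and acid chloride 25. The ester goes on last because it would not survive the organometallic steps; the tertiary hydroxyl of 24 needs no protection.

**C4–isopropyl bond and C6–O bond.** Diol 24 is traced to boryl ketone 20, nucleophile 21 and oxidant 22. The isopropyl group is added to the C4 ketone only when C5 is already sp3, because the seven-ring branch at C5 and the C1 methyl then shield the same face and leave one face open. The C6 oxygen is carried as a C–B bond, which tolerates the addition and is oxidised with retention.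

**C6–B and C5–H bonds.** Boryl ketone 20 comes from dienone 18 and diboron 19 by conjugate borylation. The enone polarisation distinguishes C5=C6 from the isolated C8=C9 alkene, which hydroboration or epoxidation would not do. The forward reaction has to deliver boron to C6 and hydrogen to C5 on the face away from the C1 methyl.

**C1–C10 bond (key disconnection).** Dienone 18 is cut at C1–C10 and reconnected between C6 and C8 to give the cis-dialkenylcyclopropane 17. This is the only 3,3-mapping of the ring that leaves C7 as the cyclopropane CH2, puts the new σ-bond on the β-carbon of a 3-methylcyclopentenone, and leaves C8=C9 where the target has it. One step then builds the seven-membered ring, the quaternary centre and both alkene positions from a monocyclic enone that carries a C6 substituent.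

**C5–C6 bond.** Compound 17 is cut between the enone α-carbon and the cyclopropane into iodide 10 and bromoenone 14. An sp2–sp3 cross-coupling with retention at the cyclopropyl carbon keeps the cis relation that the rearrangement needs.

**Cyclopropane.** Iodide 10 is traced through aldehyde 8 and alcohol 7 to the Z-iodoalkene 5. The cyclopropane CH2 (C7) comes from 6 in a hydroxyl-directed asymmetric cyclopropanation, which sets both cyclopropane stereocentres and so, through the key step, the absolute configuration of C1. The ethenyl group is made from the directing CH2OH with 9, and 5 comes from 1, 2 and 3.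

**Bromoenone.** Compound 14 comes from 11 and 12 by bromination and loss of HBr.

## Alternatives that were turned down

**Alternative 1:** the textbook cut at C8=C9. Ring-closing metathesis of diene A1 (second-generation Grubbs catalyst) would close the seven-membered ring. A1 would come from 11 by conjugate addition, aldol trapping of the enolate and isopropyl addition. This is the shortest route on paper and was turned down for a structural reason, not for length. C5 has to be set on a monocyclic cyclopentanone enolate next to a quaternary carbon whose two substituents (CH3 and CH2CH=CH2) are almost the same size, so the electrophile has no clear face. Because C4 and C6 are then set relative to C5, the error is passed on to three stereocentres and cannot be corrected after the isopropyl addition. An enantioselective conjugate allylation at a β-methyl enone is also not a general reaction.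

**Alternative 2:** cut at C6–C7. An intramolecular carbonyl-ene reaction of hydroxy aldehyde A2 (Me2AlCl; 2-methylallyl donor tethered through its central carbon) would close the ring and create C6 in a chelate with the C4 oxygen. It was turned down because in the cyclic ene transition state the hydrogen is taken from the methyl group, not from the ring CH2. That gives the exocyclic C8 methylene, and a later isomerisation has no reason to choose C8=C9 over C7=C8. A2 also carries the C5 problem of Alternative 1.

**Alternative 3:** cut at C4–C5, the aldol retron C4(OH)–C5–C6=O. Diketone A3 would undergo intramolecular aldol cyclopentannulation onto the seven-membered ketone, followed by hydroxyl-directed reduction with Me4NBH(OAc)3, which would give the 1,3-anti diol reliably. It was turned down for three reasons. A five-membered ring closing onto a ring enolate from a chain on the neighbouring carbon gives the cis-fused ketol kinetically. Equilibration by retro-aldol needs base, under which the more acidic C7–H lets C8=C9 move into conjugation with the C6 ketone. And A3 needs its own asymmetric construction of C1, so nothing is saved.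

Key step: step 7

Assumption: the dioxaborolane controller in step 2 is taken to induce in its usual facial sense on this trisubstituted iodoalkene; should the antipode of 7 form, the enantiomeric controller is used and nothing else changes.

## Route

Step 1
Reactants: 1 prop-2-yn-1-ol; 2 methylmagnesium bromide; 3 iodine
Product: 5 (Z)-3-iodo-2-methylprop-2-en-1-ol, via alkenylmagnesium alkoxide 4 (not isolated)
Conditions: MeMgBr (2.5 equiv), CuI (10 mol%), THF, −10 °C to rt; then I2, THF, −78 to 0 °C
Reagents that add atoms: methylmagnesium bromide C[Mg]Br; iodine II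
Why: Copper-catalysed anti-carbomagnesiation of the propargylic alkoxide gives a five-membered oxamagnesacycle in which magnesium and CH2O are necessarily cis; iodinolysis of the C–Mg bond with retention gives the Z-iodoalkene.

Step 2
Reactants: 5 (Z)-3-iodo-2-methylprop-2-en-1-ol; 6 diiodomethane
Product: 7 [(1R,2R)-2-iodo-1-methylcyclopropyl]methanol
Conditions: Et2Zn, CH2I2, DME, (4R,5R)-2-butyl-N,N,N',N'-tetramethyl-1,3,2-dioxaborolane-4,5-dicarboxamide (1.2 equiv), CH2Cl2, −10 °C to rt
Reagents that add atoms: diiodomethane ICI
Why: Charette asymmetric Simmons–Smith cyclopropanation: the zinc alkoxide bound to the chiral dioxaborolane directs the zinc carbenoid to one alkene face. The addition is stereospecifically syn, so iodine stays cis to CH2OH and both cyclopropane stereocentres are set together.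

Step 3
Reactants: 7 [(1R,2R)-2-iodo-1-methylcyclopropyl]methanol
Product: 8 (1R,2R)-2-iodo-1-methylcyclopropane-1-carbaldehyde
Conditions: Dess–Martin periodinane, NaHCO3, CH2Cl2, 0 °C to rt
Reagents that add atoms: none
Why: Dess–Martin oxidation of a primary alcohol; the α-carbon is quaternary, so nothing can epimerise, and the cyclopropyl iodide is inert.

Step 4
Reactants: 8 (1R,2R)-2-iodo-1-methylcyclopropane-1-carbaldehyde; 9 methyltriphenylphosphonium bromide
Product: 10 (1R,2R)-1-ethenyl-2-iodo-1-methylcyclopropane
Conditions: Ph3PCH3Br, KN(SiMe3)2, THF, −78 to 0 °C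
Reagents that add atoms: methyltriphenylphosphonium bromide C[P+](c1ccccc1)(c1ccccc1)c1ccccc1.[Br-]
Why: Wittig methylenation of a non-enolisable aldehyde; the stereocentres are untouched. The volatile product is best carried on as an ether solution.

Step 5
Reactants: 11 3-methylcyclopent-2-en-1-one; 12 bromine
Product: 14 2-bromo-3-methylcyclopent-2-en-1-one, via dibromo ketone 13 (not isolated)
Conditions: Br2, CH2Cl2, 0 °C; then Et3N, 0 °C to rt
Reagents that add atoms: bromine BrBr
Why: Bromination–dehydrobromination: bromine adds to the enone alkene, and the amine removes the acidic α-hydrogen with loss of the tertiary β-bromide (E1cB) to give the α-bromo enone.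

Step 6
Reactants: 10 (1R,2R)-1-ethenyl-2-iodo-1-methylcyclopropane; 14 2-bromo-3-methylcyclopent-2-en-1-one
Product: 17 2-[(1R,2R)-2-ethenyl-2-methylcyclopropyl]-3-methylcyclopent-2-en-1-one, via cyclopropyllithium 15 (not isolated), via cyclopropylzinc chloride 16 (not isolated)
Conditions: t-BuLi (2.1 equiv), Et2O, −78 °C; ZnCl2, THF, −78 to 0 °C; then 14, Pd(PPh3)4 (5 mol%), THF, 25–40 °C
Reagents that add atoms: 2-bromo-3-methylcyclopent-2-en-1-one CC1=C(Br)C(=O)CC1
Why: Iodine–lithium exchange on a cyclopropyl iodide goes with retention, and the cyclopropyllithium is configurationally stable at −78 °C. Transmetalation to zinc and Negishi coupling under zerovalent palladium also retain configuration at the cyclopropyl carbon, so the enone (new C5–C6 bond) ends up cis to the ethenyl group; no stereocentre is created.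

Step 7
Reactants: 17 2-[(1R,2R)-2-ethenyl-2-methylcyclopropyl]-3-methylcyclopent-2-en-1-one
Product: 18 (3aR)-3a,6-dimethyl-3,3a,4,7-tetrahydroazulen-1(2H)-one
Conditions: degassed toluene (0.05 M), 2,6-di-tert-butyl-4-methylphenol (cat.), 110–130 °C, sealed tube
Reagents that add atoms: none
Why: Thermal 3,3-sigmatropic (Cope) rearrangement of a cis-1,2-dialkenylcyclopropane: in the boat transition state both alkenes lie over the three-membered ring, the cyclopropane bond C6–C8 between the two alkenyl-bearing carbons breaks, and the β-carbon of the enone (C1) bonds to the ethenyl terminus (C10). The closest known reaction type is the divinylcyclopropane–cycloheptadiene rearrangement of cyclopropyl-substituted cycloalkenones used for cycloheptannulation, including cases that create a quaternary carbon at the ring fusion. The seven-membered ring is closed by the sigmatropic shift itself, a strain-driven four-atom ring expansion of the cyclopropane through a six-centre boat, not by an end-to-end cyclisation. The one new stereocentre, the quaternary C1 (C3a of 18), is set by chirality transfer from the two cyclopropane stereocentres, which are consumed: the boat fixes which face of the C5=C1 alkene meets C10, so (1R,2R)-17 should give (3aR)-18. The alkene positions are not a matter of selectivity: the bond shift leaves C8=C9 one carbon (C7, the former cyclopropane CH2) away from C6 and puts C5=C6 in conjugation with the ketone. The step needs the cis relation of the two alkenyl groups, secured by the Z-alkene of 5 and by retention in steps 2 to 6, and a rearrangement temperature below that at which the cyclopropane bond homolyses. The methyl group on the reacting enone terminus points into the boat and slows the shift, hence the planned heating, and relief of ring strain makes the step irreversible.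

Step 8
Reactants: 18 (3aR)-3a,6-dimethyl-3,3a,4,7-tetrahydroazulen-1(2H)-one; 19 bis(pinacolato)diboron
Product: 20 (3aR,8S,8aR)-3a,6-dimethyl-8-(4,4,5,5-tetramethyl-1,3,2-dioxaborolan-2-yl)-3,3a,4,7,8,8a-hexahydroazulen-1(2H)-one
Conditions: B2pin2, CuCl (5 mol%), bis[2-(diphenylphosphino)phenyl] ether (5 mol%), NaOt-Bu (10 mol%), MeOH (2 equiv), THF, −20 to 0 °C; pH 7 buffer work-up
Reagents that add atoms: bis(pinacolato)diboron CC1(C)OB(OC1(C)C)B1OC(C)(C)C(C)(C)O1
Why: Copper-catalysed conjugate borylation: the boryl–copper species adds to the enone alkene and methanol protonates the copper enolate, while the isolated C8=C9 alkene is inert. The C1 methyl is pseudo-axial over the β face of C5=C6 (C10 is held pseudo-equatorial by the seven-membered ring), so boron at C6 and hydrogen at C5 should both enter from the α face. That gives the trans ring fusion and the C–B bond that becomes the 6α-oxygen.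

Step 9
Reactants: 20 (3aR,8S,8aR)-3a,6-dimethyl-8-(4,4,5,5-tetramethyl-1,3,2-dioxaborolan-2-yl)-3,3a,4,7,8,8a-hexahydroazulen-1(2H)-one; 21 isopropylmagnesium chloride; 22 hydrogen peroxide
Product: 24 (3R,3aS,4S,8aR)-6,8a-dimethyl-3-(propan-2-yl)-1,2,3,3a,4,5,8,8a-octahydroazulene-3,4-diol, via boronate carbinol 23 (not isolated)
Conditions: i-PrMgCl, CeCl3, THF, −78 °C; then H2O2, NaOH, THF/H2O, 0 °C
Reagents that add atoms: isopropylmagnesium chloride CC(C)[Mg]Cl; hydrogen peroxide OO
Why: Organocerium 1,2-addition, which limits enolisation and hydride transfer from the branched nucleophile, should occur on the α face of the cyclopentanone, anti to both the seven-ring branch at C5 and the C1 methyl, and so sets the tertiary carbinol (3R). The C–B bond is then oxidised with retention to the secondary alcohol (4S); at this point C5 can no longer epimerise.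

Step 10
Reactants: 24 (3R,3aS,4S,8aR)-6,8a-dimethyl-3-(propan-2-yl)-1,2,3,3a,4,5,8,8a-octahydroazulene-3,4-diol; 25 3,4-dimethoxybenzoyl chloride
Product: 26 (3R,3aS,4S,8aR)-3-hydroxy-6,8a-dimethyl-3-(propan-2-yl)-1,2,3,3a,4,5,8,8a-octahydroazulen-4-yl 3,4-dimethoxybenzoate
Conditions: 3,4-(MeO)2C6H3COCl, Et3N, DMAP (cat.), CH2Cl2, 0 °C to rt
Reagents that add atoms: 3,4-dimethoxybenzoyl chloride COc1ccc(cc1OC)C(Cl)=O
Why: Nucleophilic-catalysed acylation of the secondary alcohol; the tertiary alcohol, flanked by the isopropyl group and C5, should not be acylated under these conditions.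

## Compound list

1 | prop-2-yn-1-ol | C#CCO | starting material
2 | methylmagnesium bromide | C[Mg]Br | starting material
3 | iodine | II | starting material
4 | bromomagnesium (Z)-3-(bromomagnesio)-2-methylprop-2-en-1-olate (magnesium cis to CH2O) | Br[Mg]OC/C(C)=C\[Mg]Br | intermediate
5 | (Z)-3-iodo-2-methylprop-2-en-1-ol | OC/C(C)=C\I | intermediate
6 | diiodomethane | ICI | starting material
7 | [(1R,2R)-2-iodo-1-methylcyclopropyl]methanol (iodine cis to CH2OH) | I[C@@H]1C[C@]1(C)CO | intermediate
8 | (1R,2R)-2-iodo-1-methylcyclopropane-1-carbaldehyde | I[C@@H]1C[C@]1(C)C=O | intermediate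
9 | methyltriphenylphosphonium bromide | C[P+](c1ccccc1)(c1ccccc1)c1ccccc1.[Br-] | starting material
10 | (1R,2R)-1-ethenyl-2-iodo-1-methylcyclopropane (iodine cis to ethenyl) | I[C@@H]1C[C@]1(C)C=C | intermediate
11 | 3-methylcyclopent-2-en-1-one | CC1=CC(=O)CC1 | starting material
12 | bromine | BrBr | starting material
13 | 2,3-dibromo-3-methylcyclopentan-1-one (racemic, not isolated) | CC1(Br)CCC(=O)C1Br | intermediate
14 | 2-bromo-3-methylcyclopent-2-en-1-one | CC1=C(Br)C(=O)CC1 | intermediate
15 | [(1R,2S)-2-ethenyl-2-methylcyclopropyl]lithium (lithium cis to ethenyl) | [Li][C@@H]1C[C@]1(C)C=C | intermediate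
16 | chloro[(1R,2R)-2-ethenyl-2-methylcyclopropyl]zinc (zinc cis to ethenyl) | Cl[Zn][C@@H]1C[C@]1(C)C=C | intermediate
17 | 2-[(1R,2R)-2-ethenyl-2-methylcyclopropyl]-3-methylcyclopent-2-en-1-one (enone cis to ethenyl) | CC1=C([C@@H]2C[C@]2(C)C=C)C(=O)CC1 | intermediate
18 | (3aR)-3a,6-dimethyl-3,3a,4,7-tetrahydroazulen-1(2H)-one | C[C@]12CCC(=O)C1=CCC(C)=CC2 | intermediate
19 | bis(pinacolato)diboron | CC1(C)OB(OC1(C)C)B1OC(C)(C)C(C)(C)O1 | starting material
20 | (3aR,8S,8aR)-3a,6-dimethyl-8-(4,4,5,5-tetramethyl-1,3,2-dioxaborolan-2-yl)-3,3a,4,7,8,8a-hexahydroazulen-1(2H)-one | CC1(C)OB(OC1(C)C)[C@H]1CC(C)=CC[C@@]2(C)CCC(=O)[C@H]12 | intermediate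
21 | isopropylmagnesium chloride | CC(C)[Mg]Cl | starting material
22 | hydrogen peroxide | OO | starting material
23 | (3R,3aR,4S,8aR)-6,8a-dimethyl-3-(propan-2-yl)-4-(4,4,5,5-tetramethyl-1,3,2-dioxaborolan-2-yl)-1,2,3,3a,4,5,8,8a-octahydroazulen-3-ol (not isolated) | CC1(C)OB(OC1(C)C)[C@H]1CC(C)=CC[C@@]2(C)CC[C@@](O)(C(C)C)[C@H]12 | intermediate
24 | (3R,3aS,4S,8aR)-6,8a-dimethyl-3-(propan-2-yl)-1,2,3,3a,4,5,8,8a-octahydroazulene-3,4-diol | O[C@H]1CC(C)=CC[C@@]2(C)CC[C@@](O)(C(C)C)[C@H]12 | intermediate
25 | 3,4-dimethoxybenzoyl chloride | COc1ccc(cc1OC)C(Cl)=O | starting material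
26 | (3R,3aS,4S,8aR)-3-hydroxy-6,8a-dimethyl-3-(propan-2-yl)-1,2,3,3a,4,5,8,8a-octahydroazulen-4-yl 3,4-dimethoxybenzoate | COc1ccc(C(=O)O[C@H]2CC(C)=CC[C@@]3(C)CC[C@@](O)(C(C)C)[C@H]23)cc1OC | target

## Step count and least certain steps

Total number of steps: 10 (steps 1–4 and step 5 converge in step 6). Longest linear sequence: 9 steps (1, 2, 3, 4, 6, 7, 8, 9, 10).

**Step 7 (key step).** The methyl group on the reacting enone terminus points into the boat transition state and slows the shift. If the temperature has to be raised further, reversible homolysis of the cyclopropane bond flanked by the two alkenyl groups would scramble the cyclopropane centres (cis–trans stereomutation) and erode the enantiomeric purity that is transferred to C1. The fallback drops the pericyclic step, sets out from 11 and comes back at 18: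
- Enantioselective conjugate addition of (1,3-dioxolan-2-ylmethyl)magnesium bromide to 11 (CuCl with a chiral imidazolinium-derived carbene ligand), aldol trapping of the enolate with 3-methylbut-3-enal and dehydration (MsCl, Et3N, then DBU) would give the acetal dienone (2E,3R)-3-(1,3-dioxolan-2-ylmethyl)-3-methyl-2-(3-methylbut-3-en-1-ylidene)cyclopentan-1-one F1.
- Mild aqueous acid would free the aldehyde 2-[(1R,2E)-1-methyl-2-(3-methylbut-3-en-1-ylidene)-3-oxocyclopentyl]acetaldehyde F2.
- Wittig methylenation at −78 °C, where the aldehyde reacts before the hindered enone, would give the triene (2E,3R)-3-methyl-2-(3-methylbut-3-en-1-ylidene)-3-(prop-2-en-1-yl)cyclopentan-1-one F3.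
- Ring-closing metathesis with the second-generation Grubbs catalyst would close C8=C9 and give 18.

C5 stays sp2 throughout, so the weak point of Alternative 1 does not arise.

**Step 8.** Three processes can go wrong: poor facial selectivity of the boryl–copper addition, protonation of the copper enolate at C5 on the face of the C1 methyl (cis ring fusion, favoured if the ketone equilibrates under the basic conditions), and alkoxide-induced migration of C5=C6 towards C7 and into conjugation with C8=C9. The facial argument rests on the C1 methyl alone, and C5 stays epimerisable until step 9. The fallback places the oxygen by epoxide closure instead, sets out from 18 and comes back at 24. Weitz–Scheffer epoxidation (t-BuOOH, DBU), in which the ring closes at C5 directly beside the C1 methyl, would give the 5α,6α-epoxy ketone (8,8a-epoxide of 18, oxygen anti to the 3a-methyl group) F4. Reductive opening with SmI2 (THF/MeOH, −90 °C), with protonation inside the samarium chelate under non-equilibrating conditions, would give the ketol (3aR,8S,8aS)-8-hydroxy-3a,6-dimethyl-3,3a,4,7,8,8a-hexahydroazulen-1(2H)-one F5. Treating F5 with i-PrMgCl/CeCl3 as in step 9, without the oxidative work-up, would give 24.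

**Step 9.** Enolisation of the hindered ketone or hydride transfer from the secondary organometallic would return ketone or give the secondary alcohol, and attack at boron would consume reagent. The fallback introduces the three carbons as an sp2 nucleophile, sets out from 20 and comes back at 24. Addition of the organocerium reagent made from isopropenylmagnesium bromide and CeCl3, followed by the same oxidative work-up, would give the isopropenyl diol (3S,3aS,4S,8aR)-6,8a-dimethyl-3-(prop-1-en-2-yl)-1,2,3,3a,4,5,8,8a-octahydroazulene-3,4-diol F6. Hydrogenation with RhCl(PPh3)3/H2, which reduces the 1,1-disubstituted alkene much faster than the trisubstituted ring alkene, would give 24.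

**Step 6.** Transmetalation and reductive elimination may be slow for a hindered secondary cyclopropylzinc at a tetrasubstituted bromoalkene, which would lead to protodemetalation and homocoupling. The fallback reverses the polarity of the coupling, sets out from 14 and 10 and comes back at 17. Miyaura borylation of 14 (B2pin2, PdCl2(dppf), KOAc) would give the boronate 3-methyl-2-(4,4,5,5-tetramethyl-1,3,2-dioxaborolan-2-yl)cyclopent-2-en-1-one F7. Suzuki–Miyaura coupling of F7 with iodide 10 (Pd(PPh3)4, CsF), which also retains configuration at the cyclopropyl carbon, would give 17; any 17 that rearranges under the coupling conditions simply moves on to 18.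

**Step 2.** Methylene transfer to an iodine-bearing, electron-poor trisubstituted alkene may be slow, and the level of induction may suffer. The fallback brings the iodine in after the cyclopropanation, sets out from 4 and comes back at 7. Quenching 4 with Bu3SnCl instead of iodine would give (Z)-2-methyl-3-(tributylstannyl)prop-2-en-1-ol F8. The same dioxaborolane-mediated cyclopropanation on this electron-rich alkenylstannane would give [(1R,2R)-1-methyl-2-(tributylstannyl)cyclopropyl]methanol F9. Tin–iodine exchange with I2 in CH2Cl2 at 0 °C, with retention, would give 7.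

## Further compounds

F1 | step 7 | (2E,3R)-3-(1,3-dioxolan-2-ylmethyl)-3-methyl-2-(3-methylbut-3-en-1-ylidene)cyclopentan-1-one | C[C@]1(CC2OCCO2)CCC(=O)/C1=C/CC(C)=C
F2 | step 7 | 2-[(1R,2E)-1-methyl-2-(3-methylbut-3-en-1-ylidene)-3-oxocyclopentyl]acetaldehyde | C[C@]1(CC=O)CCC(=O)/C1=C/CC(C)=C
F3 | step 7 | (2E,3R)-3-methyl-2-(3-methylbut-3-en-1-ylidene)-3-(prop-2-en-1-yl)cyclopentan-1-one | C[C@]1(CC=C)CCC(=O)/C1=C/CC(C)=C
F4 | step 8 | (3aR)-8,8a-epoxy-3a,6-dimethyl-3,3a,4,7,8,8a-hexahydroazulen-1(2H)-one, epoxide oxygen anti to the 3a-methyl group | O1[C@H]2CC(C)=CC[C@@]3(C)CCC(=O)[C@]123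
F5 | step 8 | (3aR,8S,8aS)-8-hydroxy-3a,6-dimethyl-3,3a,4,7,8,8a-hexahydroazulen-1(2H)-one | O[C@H]1CC(C)=CC[C@@]2(C)CCC(=O)[C@H]12
F6 | step 9 | (3S,3aS,4S,8aR)-6,8a-dimethyl-3-(prop-1-en-2-yl)-1,2,3,3a,4,5,8,8a-octahydroazulene-3,4-diol | O[C@H]1CC(C)=CC[C@@]2(C)CC[C@@](O)(C(C)=C)[C@H]12
F7 | step 6 | 3-methyl-2-(4,4,5,5-tetramethyl-1,3,2-dioxaborolan-2-yl)cyclopent-2-en-1-one | CC1=C(B2OC(C)(C)C(C)(C)O2)C(=O)CC1
F8 | step 2 | (Z)-2-methyl-3-(tributylstannyl)prop-2-en-1-ol | OC/C(C)=C\[Sn](CCCC)(CCCC)CCCC
F9 | step 2 | [(1R,2R)-1-methyl-2-(tributylstannyl)cyclopropyl]methanol | CCCC[Sn](CCCC)(CCCC)[C@@H]1C[C@]1(C)CO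
A1 | alternative 1 | (1R,2S,3R)-2-[(1S)-1-hydroxy-3-methylbut-3-en-1-yl]-3-methyl-1-(propan-2-yl)-3-(prop-2-en-1-yl)cyclopentan-1-ol | O[C@@H](CC(C)=C)[C@H]1[C@](O)(C(C)C)CC[C@]1(C)CC=C
A2 | alternative 2 | (1R,2R,5S)-2-hydroxy-5-methyl-5-(3-methylbut-3-en-1-yl)-2-(propan-2-yl)cyclopentane-1-carbaldehyde | O=C[C@H]1[C@](O)(C(C)C)CC[C@]1(C)CCC(C)=C
A3 | alternative 3 | (3R)-3,6-dimethyl-3-(4-methyl-3-oxopentyl)cyclohept-5-en-1-one | CC(C)C(=O)CC[C@]1(C)CC=C(C)CC(=O)C1
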